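**Plan**

1. Retrosynthesis: remove three MOM ethers, cut O1–C2 (oxa-Michael) and the Cα=Cβ bond (Claisen–Schmidt) to give ring A acetophenone 19 and ring B aldehyde 15, which already carries its pyran.
2. In 15 cut both bonds from ring B to the pyran, C5'–CH and C4'–O (the O–C(CH3)2 bond forms in the same cascade). Ring B becomes an aryne across C4'–C5', and the pyran atoms O–C(CH3)2–CH=CH become 3-methylbut-2-enal, already at the right oxidation level.
3. Enabling feature: C4' and C5' are adjacent and each is flanked by a C–H (C3', C6'). A temporary bromine at C6', beside the triple bond, decides which aryne carbon takes oxygen, then acidifies C1' for formylation, and is then removed.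
4. Forward: aryne precursor, then the pyran on ring B (key step), then formylation and debromination. Ring A ketone by C-prenylation and selective MOM protection. Chalcone, then ring C closed through the only free phenol, which lies next to the prenyl group (gives 8-prenyl).
5. Stereochemistry: C2 is formed racemic. The (2S) enantiomer is secured by catalyst-controlled kinetic resolution (asymmetric transfer hydrogenation consumes the 2R enantiomer), and mild acidic deprotection leaves C2 untouched.

Key step: step 3

Remark: 4-(methoxymethoxy)phenol 1 is assumed purchasable (otherwise one step from hydroquinone); target locants follow flavanone numbering, building blocks follow 2H-chromene numbering.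

**Route**

Step 1
Reactants: 1 4-(methoxymethoxy)phenol
Product: 2 2,6-dibromo-4-(methoxymethoxy)phenol
Conditions: NBS (2.05 equiv), iPr2NH (10 mol %), CH2Cl2, 0 °C to rt
Reagents that add atoms: N-bromosuccinimide, O=C1CCC(=O)N1Br
Why: Amine-mediated electrophilic bromination of phenols is ortho-selective, the para position is blocked, and the neutral medium should spare the MOM acetal.

Step 2
Reactants: 2 2,6-dibromo-4-(methoxymethoxy)phenol
Product: 6 2-bromo-4-(methoxymethoxy)-6-(trimethylsilyl)phenyl trifluoromethanesulfonate, via O-trimethylsilyl ether 3 (not isolated), via aryllithium 4 (not isolated), via lithium phenoxide 5 (not isolated)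
Conditions: HN(SiMe3)2, THF, 65 °C, then evaporation; n-BuLi (1.05 equiv), THF, −78 °C to rt; Tf2O, −78 °C to 0 °C
Reagents that add atoms: hexamethyldisilazane, C[Si](C)(C)N[Si](C)(C)C; trifluoromethanesulfonic anhydride, O=S(=O)(OS(=O)(=O)C(F)(F)F)C(F)(F)F
Why: O-silylation, bromine–lithium exchange of one of the two equivalent bromides and anionic 1,3-silyl shift from O to C (retro-Brook rearrangement) should give the ortho-silyl phenoxide, which Tf2O traps as the ortho-silylaryl triflate aryne precursor; the symmetry of 2 removes any choice between the bromides.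

Step 3
Reactants: 6 2-bromo-4-(methoxymethoxy)-6-(trimethylsilyl)phenyl trifluoromethanesulfonate; 7 3-methylbut-2-enal
Product: 11 5-bromo-7-(methoxymethoxy)-2,2-dimethyl-2H-chromene, via aryne 8 (not isolated), via benzoxete 9 (not isolated), via ortho-quinone methide 10 (not isolated)
Conditions: CsF (3 equiv), 7 (5 equiv), MeCN, rt, slow addition of 6
Reagents that add atoms: none
Why: Fluoride-induced 1,2-elimination of 6 gives aryne 8, whose triple bond is polarised by the C–Br bond beside it, so the carbonyl oxygen of 7 adds to the aryne carbon remote from bromine (the one flanked by C–H) and the aryl anion, which develops on the carbon next to bromine where it is inductively stabilised, closes on the oxocarbenium carbon to give benzoxete 9 (stepwise polar [2+2], four-membered ring by collapse of the zwitterion). Thermal 4π ring opening of 9 gives ortho-quinone methide 10, and disrotatory oxa-6π electrocyclisation of the isomer with the butenylidene chain syn to the carbonyl closes the pyran ring and restores the aromatic sextet, so the two aryne carbons end up bearing the ring oxygen and the vinylic CH. The closest known reaction type is the formation of 2H-chromenes from arynes and α,β-unsaturated aldehydes, a relative of aryne insertion into the C=O bond of formamides. No stereocentre remains in 11, since the sp3 carbon of 9 is lost on ring opening. The step needs regioselectivity of oxygen versus carbon attachment, secured by the bromine beside the triple bond (the meta acetal oxygen opposes it only weakly), and chemoselectivity against capture of 10 by a second aryne, secured by excess 7 and slow generation of 8.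

Step 4
Reactants: 11 5-bromo-7-(methoxymethoxy)-2,2-dimethyl-2H-chromene
Product: 14 5-bromo-7-(methoxymethoxy)-2,2-dimethyl-2H-chromene-6-carbaldehyde, via aryllithium 12 (not isolated), via lithium hemiaminal alkoxide 13 (not isolated)
Conditions: LiN(iPr)2 (1.2 equiv), THF, −78 °C; DMF, −78 °C to 0 °C; H2O
Reagents that add atoms: N,N-dimethylformamide, CN(C)C=O
Why: Deprotonative ortho-lithiation should occur at C6, the only ring hydrogen flanked by the inductively acidifying bromine and the chelating MOM ether (as in lithium amide metalation of 3-bromoanisole), and DMF formylation of the aryllithium (Bouveault reaction) follows, the low temperature preventing loss of LiBr.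

Step 5
Reactants: 14 5-bromo-7-(methoxymethoxy)-2,2-dimethyl-2H-chromene-6-carbaldehyde
Product: 15 7-(methoxymethoxy)-2,2-dimethyl-2H-chromene-6-carbaldehyde
Conditions: Pd(PPh3)4 (5 mol %), HCO2Na (3 equiv), DMF, 80 °C
Reagents that add atoms: none
Why: Formate hydrodebromination proceeds by oxidative addition of zerovalent palladium into the C–Br bond activated by the ortho formyl group, formate exchange, decarboxylation and C–H reductive elimination, conditions to which the aldehyde, the chromene alkene and the MOM ether should be inert.

Step 6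
Reactants: 16 1-(2,4,6-trihydroxyphenyl)ethan-1-one; 17 1-bromo-3-methylbut-2-ene
Product: 18 1-[2,4,6-trihydroxy-3-(3-methylbut-2-en-1-yl)phenyl]ethan-1-one
Conditions: 17 (0.9 equiv), DBU (1.0 equiv), THF, 0 °C to rt
Reagents that add atoms: none
Why: Nuclear C-alkylation of the ambident phloroglucinol-type phenoxide with an allylic bromide; the two free ring positions are equivalent, so mono-prenylation gives a single regioisomer and a deficit of 17 limits double alkylation.

Step 7
Reactants: 18 1-[2,4,6-trihydroxy-3-(3-methylbut-2-en-1-yl)phenyl]ethan-1-one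
Product: 19 1-[2-hydroxy-4,6-bis(methoxymethoxy)-3-(3-methylbut-2-en-1-yl)phenyl]ethan-1-one
Conditions: MOMCl (2.2 equiv), iPr2NEt (2.5 equiv), CH2Cl2, 0 °C
Reagents that add atoms: chloromethyl methyl ether, COCCl
Why: Selective O-alkylation should take the 4-OH (para to acetyl, most acidic) and the unhindered 6-OH, while the 2-OH, wedged between prenyl and acetyl and hydrogen-bonded to the carbonyl, stays free, which later forces ring closure on the prenyl side.

Step 8
Reactants: 19 1-[2-hydroxy-4,6-bis(methoxymethoxy)-3-(3-methylbut-2-en-1-yl)phenyl]ethan-1-one; 15 7-(methoxymethoxy)-2,2-dimethyl-2H-chromene-6-carbaldehyde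
Product: 20 (2E)-1-[2-hydroxy-4,6-bis(methoxymethoxy)-3-(3-methylbut-2-en-1-yl)phenyl]-3-[7-(methoxymethoxy)-2,2-dimethyl-2H-chromen-6-yl]prop-2-en-1-one
Conditions: KOH (aq., excess), EtOH, rt
Reagents that add atoms: none
Why: Claisen–Schmidt condensation of the methyl ketone enolate with the non-enolisable aldehyde, followed by E1cB dehydration to the E enone; MOM ethers are stable to hydroxide.

Step 9
Reactants: 20 the chalcone of step 8
Product: 21 rac-5,7-bis(methoxymethoxy)-2-[7-(methoxymethoxy)-2,2-dimethyl-2H-chromen-6-yl]-8-(3-methylbut-2-en-1-yl)-2,3-dihydro-4H-chromen-4-one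
Conditions: NaOAc, EtOH, reflux
Reagents that add atoms: none
Why: Base-mediated 6-endo-trig intramolecular oxa-Michael addition of the only free phenol (next to the prenyl group) should give the 8-prenyl flavanone; C2 is formed here without control, as the racemate.

Step 10
Reactants: 21 the racemic flavanone of step 9
Product: 22 (2S)-5,7-bis(methoxymethoxy)-2-[7-(methoxymethoxy)-2,2-dimethyl-2H-chromen-6-yl]-8-(3-methylbut-2-en-1-yl)-2,3-dihydro-4H-chromen-4-one (recovered, unreduced enantiomer)
Conditions: Cp*RhCl[(R,R)-TsDPEN] (1 mol %), HCO2H/Et3N (5:2), EtOAc, rt, stopped slightly past half conversion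
Reagents that add atoms: none
Why: Kinetic resolution by Noyori asymmetric transfer hydrogenation: the (R,R) catalyst delivers hydride to the carbonyl face that gives the 4R carbinol, which coincides with the substrate-preferred cis-selective attack only in the 2R enantiomer, so that enantiomer is reduced to the (2R,4R)-flavan-4-ol and 22 should be recovered enantiopure (at most half of 21), the alkenes being inert to the metal hydride.

Step 11
Reactants: 22 the (2S)-flavanone of step 10
Product: 23 (2S)-5,7-dihydroxy-2-(7-hydroxy-2,2-dimethyl-2H-chromen-6-yl)-8-(3-methylbut-2-en-1-yl)-2,3-dihydro-4H-chromen-4-one (target)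
Conditions: 3 M aq. HCl, MeOH, 40 °C
Reagents that add atoms: none
Why: Acid-catalysed acetal exchange with methanol removes the three MOM ethers; dilute acid at moderate temperature is chosen to spare the chromene and prenyl alkenes and to avoid opening the pyranone ring, so C2 should keep its S configuration.

**Compound list**

1 | 4-(methoxymethoxy)phenol | COCOc1ccc(O)cc1 | starting material
2 | 2,6-dibromo-4-(methoxymethoxy)phenol | COCOc1cc(Br)c(O)c(Br)c1 | intermediate
3 | [2,6-dibromo-4-(methoxymethoxy)phenoxy]trimethylsilane | COCOc1cc(Br)c(O[Si](C)(C)C)c(Br)c1 | intermediate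
4 | [3-bromo-5-(methoxymethoxy)-2-(trimethylsilyloxy)phenyl]lithium | COCOc1cc(Br)c(O[Si](C)(C)C)c([Li])c1 | intermediate
5 | lithium 2-bromo-4-(methoxymethoxy)-6-(trimethylsilyl)phenolate | COCOc1cc(Br)c([O-])c([Si](C)(C)C)c1.[Li+] | intermediate
6 | 2-bromo-4-(methoxymethoxy)-6-(trimethylsilyl)phenyl trifluoromethanesulfonate | COCOc1cc(Br)c(OS(=O)(=O)C(F)(F)F)c([Si](C)(C)C)c1 | intermediate
7 | 3-methylbut-2-enal | CC(C)=CC=O | starting material
8 | 3-bromo-5-(methoxymethoxy)benzyne | COCOC1=CC#CC(Br)=C1 | intermediate
9 | 3-bromo-5-(methoxymethoxy)-2-(2-methylprop-1-en-1-yl)-2H-benzo[b]oxete | COCOc1cc2OC(C=C(C)C)c2c(Br)c1 | intermediate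
10 | 5-bromo-3-(methoxymethoxy)-6-(3-methylbut-2-en-1-ylidene)cyclohexa-2,4-dien-1-one, butenylidene chain syn to the carbonyl | COCOC1=CC(=O)/C(=C\C=C(C)C)C(Br)=C1 | intermediate
11 | 5-bromo-7-(methoxymethoxy)-2,2-dimethyl-2H-chromene | COCOc1cc(Br)c2C=CC(C)(C)Oc2c1 | intermediate
12 | [5-bromo-7-(methoxymethoxy)-2,2-dimethyl-2H-chromen-6-yl]lithium | COCOc1cc2OC(C)(C)C=Cc2c(Br)c1[Li] | intermediate
13 | lithium [5-bromo-7-(methoxymethoxy)-2,2-dimethyl-2H-chromen-6-yl](dimethylamino)methanolate | COCOc1cc2OC(C)(C)C=Cc2c(Br)c1C([O-])N(C)C.[Li+] | intermediate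
14 | 5-bromo-7-(methoxymethoxy)-2,2-dimethyl-2H-chromene-6-carbaldehyde | COCOc1cc2OC(C)(C)C=Cc2c(Br)c1C=O | intermediate
15 | 7-(methoxymethoxy)-2,2-dimethyl-2H-chromene-6-carbaldehyde | COCOc1cc2OC(C)(C)C=Cc2cc1C=O | intermediate
16 | 1-(2,4,6-trihydroxyphenyl)ethan-1-one | CC(=O)c1c(O)cc(O)cc1O | starting material
17 | 1-bromo-3-methylbut-2-ene | CC(C)=CCBr | starting material
18 | 1-[2,4,6-trihydroxy-3-(3-methylbut-2-en-1-yl)phenyl]ethan-1-one | CC(=O)c1c(O)cc(O)c(CC=C(C)C)c1O | intermediate
19 | 1-[2-hydroxy-4,6-bis(methoxymethoxy)-3-(3-methylbut-2-en-1-yl)phenyl]ethan-1-one | CC(=O)c1c(O)c(CC=C(C)C)c(OCOC)cc1OCOC | intermediate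
20 | (2E)-1-[2-hydroxy-4,6-bis(methoxymethoxy)-3-(3-methylbut-2-en-1-yl)phenyl]-3-[7-(methoxymethoxy)-2,2-dimethyl-2H-chromen-6-yl]prop-2-en-1-one | COCOc1cc(OCOC)c(C(=O)/C=C/c2cc3C=CC(C)(C)Oc3cc2OCOC)c(O)c1CC=C(C)C | intermediate
21 | rac-5,7-bis(methoxymethoxy)-2-[7-(methoxymethoxy)-2,2-dimethyl-2H-chromen-6-yl]-8-(3-methylbut-2-en-1-yl)-2,3-dihydro-4H-chromen-4-one | COCOc1cc(OCOC)c2C(=O)CC(c3cc4C=CC(C)(C)Oc4cc3OCOC)Oc2c1CC=C(C)C | intermediate
22 | (2S)-5,7-bis(methoxymethoxy)-2-[7-(methoxymethoxy)-2,2-dimethyl-2H-chromen-6-yl]-8-(3-methylbut-2-en-1-yl)-2,3-dihydro-4H-chromen-4-one | COCOc1cc(OCOC)c2C(=O)C[C@@H](c3cc4C=CC(C)(C)Oc4cc3OCOC)Oc2c1CC=C(C)C | intermediate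
23 | (2S)-5,7-dihydroxy-2-(7-hydroxy-2,2-dimethyl-2H-chromen-6-yl)-8-(3-methylbut-2-en-1-yl)-2,3-dihydro-4H-chromen-4-one | CC(C)=CCc1c(O)cc(O)c2c1O[C@H](c1cc3c(cc1O)OC(C)(C)C=C3)CC2=O | target

**Step count and risks**

Total step count: 11. Longest linear sequence: 9 steps (steps 1, 2, 3, 4, 5, 8, 9, 10, 11).

Steps most likely to fail:

Step 3. The enal oxygen may capture the aryne too slowly, so that the aryne is consumed unproductively, or the ortho-quinone methide may be intercepted by a second aryne before it electrocyclises. The fallback sets out from 6 and separates the two events. Aryne 8 is generated with CsF in MeCN containing DMF, whose amide oxygen is a much better aryne acceptor. The same bromine-controlled C=O insertion, followed by aqueous hydrolysis of the aminal, should give 2-bromo-6-hydroxy-4-(methoxymethoxy)benzaldehyde F1. Condensation of this salicylaldehyde with 2-methylprop-1-enylboronic acid (CC(C)=CB(O)O) and dibenzylamine in dioxane at 90 °C (Petasis-type alkenyl transfer to the iminium ion, loss of the amine, oxa-6π electrocyclisation) comes back to the route at 11.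

Step 4. Deprotonation may compete at C8 between the two ether oxygens, or the ortho-bromoaryllithium may lose LiBr. The fallback sets out from 11. Bromine–lithium exchange (n-BuLi, THF, −78 °C) and a methanol quench should give 7-(methoxymethoxy)-2,2-dimethyl-2H-chromene F2. Brief treatment with dilute HCl in MeOH at rt should free 2,2-dimethyl-2H-chromen-7-ol F3. Magnesium phenoxide-directed ortho-formylation (MgCl2, Et3N, paraformaldehyde, MeCN, reflux) should go to the less hindered ortho position C6 and give 7-hydroxy-2,2-dimethyl-2H-chromene-6-carbaldehyde F4. Re-protection with MOMCl and iPr2NEt comes back to the route at 15, so step 5 is no longer needed.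

Step 10. The rate difference between the enantiomers in hydride transfer may be too small (hindered 5-alkoxy ketone, ortho-substituted 2-aryl group), or base-induced ring opening and reclosure may erode the enantiomeric purity during the resolution. The fallback sets out from 21 and replaces the chemical resolution by a physical one: preparative HPLC on an amylose tris(3,5-dimethylphenylcarbamate) stationary phase (hexane/iPrOH) should separate 22 from (2R)-5,7-bis(methoxymethoxy)-2-[7-(methoxymethoxy)-2,2-dimethyl-2H-chromen-6-yl]-8-(3-methylbut-2-en-1-yl)-2,3-dihydro-4H-chromen-4-one F5. The latter can be re-racemised to 21 through chalcone 20 under the conditions of step 9 and recycled. The fallback comes back to the route at 22.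

**Further compounds**

F1 | step 3 | 2-bromo-6-hydroxy-4-(methoxymethoxy)benzaldehyde | COCOc1cc(O)c(C=O)c(Br)c1
F2 | step 4 | 7-(methoxymethoxy)-2,2-dimethyl-2H-chromene | COCOc1ccc2C=CC(C)(C)Oc2c1
F3 | step 4 | 2,2-dimethyl-2H-chromen-7-ol | CC1(C)C=Cc2ccc(O)cc2O1
F4 | step 4 | 7-hydroxy-2,2-dimethyl-2H-chromene-6-carbaldehyde | CC1(C)C=Cc2cc(C=O)c(O)cc2O1
F5 | step 10 | (2R)-5,7-bis(methoxymethoxy)-2-[7-(methoxymethoxy)-2,2-dimethyl-2H-chromen-6-yl]-8-(3-methylbut-2-en-1-yl)-2,3-dihydro-4H-chromen-4-one | COCOc1cc(OCOC)c2C(=O)C[C@H](c3cc4C=CC(C)(C)Oc4cc3OCOC)Oc2c1CC=C(C)C
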